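**Retrosynthetic overview** (ring locants: C1 ketone, C2 N-bearing, C3 =CH, C4 quaternary carbinol, C5 CHOH, C6 CH2; trienoyl chain C1′–C7′)
1. The two amide bonds are cut last: C7′–N by carbodiimide coupling with the aminocyclopentenone, C2–N by Cu-catalysed amidation of a 2-iodoenone with the (6R)-dienamide.
2. Key disconnection is C4–C1′: a radical C–H alkenylation joins the carbinol carbon of 4-hydroxycyclohexanone to the complete all-E trienoate, delivered as a trienyl sulfone (radical addition, then loss of sulfonyl radical).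
3. The adduct is dehydrogenated to an achiral p-quinol, which is desymmetrised by a chiral-phosphoric-acid acetalisation/oxa-Michael cascade to give the (4S,5R) cis-diol as its acetal. The side-chain (6R) centre comes from a Cu-catalysed asymmetric allylic methylation.
4. No carbocycle is built: the six-membered ring enters as 4-hydroxycyclohexanone and the five-membered ring as the aminocyclopentenone. The only ring formed is the temporary dioxolane (step 5), opened again in step 12.

Assumption: 27 is bought as its hydrochloride (free base: 8 non-hydrogen atoms); the tert-butyl group of 2 is a carboxyl protecting group and is not counted (diazoacetate unit: 6 non-hydrogen atoms).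
Assumption: the sense of induction of the chiral catalyst in step 8 is assigned by analogy and would be confirmed on the first batch; the mirror-image ligand is used if it is opposite. In step 5, the catalyst enantiomer that leads to 14 would be identified on the first batch.

**Route**

Step 1
Reactants: 1 furan; 2 tert-butyl diazoacetate
Product: 5 tert-butyl (2E,4E)-6-oxohexa-2,4-dienoate, via exo-cyclopropane adduct 3 (not isolated), via (2E,4Z)-dienal ester 4 (not isolated)
Conditions: furan (10 equiv), Rh2(OAc)4 (0.5 mol%), CH2Cl2, 25 °C, slow addition of 2; then I2 (2 mol%), 25 °C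
Reagents that add atoms: none
Why: Carbenoid cyclopropanation of furan followed by spontaneous electrocyclic ring opening gives the (2E,4Z)-dienal, which iodine equilibrates to the thermodynamic (2E,4E) isomer.

Step 2
Reactants: 5 tert-butyl (2E,4E)-6-oxohexa-2,4-dienoate; 6 (methylsulfonyl)acetic acid
Product: 8 tert-butyl (2E,4E,6E)-7-(methylsulfonyl)hepta-2,4,6-trienoate, via Knoevenagel sulfonyl acid 7 (not isolated)
Conditions: 6 (1.2 equiv), piperidine (20 mol%), pyridine, 80 °C
Reagents that add atoms: none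
Why: Knoevenagel–Doebner condensation with decarboxylation gives the conjugated (E)-vinyl sulfone as the thermodynamic isomer.

Step 3
Reactants: 9 4-hydroxycyclohexan-1-one; 8 tert-butyl (2E,4E,6E)-7-(methylsulfonyl)hepta-2,4,6-trienoate
Product: 10 tert-butyl (2E,4E,6E)-7-(1-hydroxy-4-oxocyclohexyl)hepta-2,4,6-trienoate
Conditions: 9 (3 equiv), Ir[dF(CF3)ppy]2(dtbbpy)PF6 (1 mol%), quinuclidine (20 mol%), Bu4NH2PO4 (25 mol%), K2HPO4 (1.5 equiv), MeCN, 450 nm LEDs, 25 °C; then I2 (3 mol%), CH2Cl2, 25 °C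
Reagents that add atoms: none
Why: Proposed new method: the quinuclidinium radical cation (made by the photoexcited iridium complex) abstracts the hydridic carbinol C–H of 9 (hydrogen-bonded to phosphate), the nucleophilic α-hydroxy radical adds to the sulfonyl-bearing terminus of 8 (vinylogously β to the ester, giving a pentadienyl-ester radical), β-scission expels MeSO2•, which is reduced to sulfinate to close the cycle, and iodine then equilibrates any Z isomers to all-E; the closest known reactions are photoredox/HAT α-C–H alkylation of alcohols with acrylates and photoredox radical vinylation with vinyl sulfones (addition–β-sulfonyl elimination); 10 is achiral, so no stereocentre is set.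

Step 4
Reactants: 10 tert-butyl (2E,4E,6E)-7-(1-hydroxy-4-oxocyclohexyl)hepta-2,4,6-trienoate
Product: 12 tert-butyl (2E,4E,6E)-7-(1-hydroxy-4-oxocyclohexa-2,5-dien-1-yl)hepta-2,4,6-trienoate, via mono-enone 11 (not isolated)
Conditions: IBX (3.5 equiv), DMSO/PhF 1:2, 70 °C
Reagents that add atoms: none
Why: Two successive IBX α,β-dehydrogenations give the cross-conjugated dienone, which cannot aromatise because C4 is quaternary; the tertiary alcohol and the electron-poor triene are inert, and 12 is achiral.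

Step 5
Reactants: 12 tert-butyl (2E,4E,6E)-7-(1-hydroxy-4-oxocyclohexa-2,5-dien-1-yl)hepta-2,4,6-trienoate
Product: 14 tert-butyl (2E,4E,6E)-7-[(2S,3aR,7aS)-2-methyl-5-oxo-3a,4,5,7a-tetrahydro-2H-1,3-benzodioxol-7a-yl]hepta-2,4,6-trienoate, via hemiacetal 13 (not isolated)
Conditions: MeCHO (3 equiv), TRIP [3,3′-bis(2,4,6-triisopropylphenyl)-1,1′-binaphthyl-2,2′-diyl hydrogen phosphate] (5 mol%, used as whichever enantiomer delivers 14 as drawn), toluene, 4 °C
Reagents that add atoms: acetaldehyde, CC=O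
Why: In this desymmetrising acetalisation/intramolecular oxa-Michael cascade the hemiacetal OH can only reach the enone on the face of the C4 oxygen, so the dioxolane is cis-fused (C5–O cis to C4–O), and the chiral phosphoric acid selects one of the two enantiotopic enone arms, giving (4S,5R).

Step 6
Reactants: 14 tert-butyl (2E,4E,6E)-7-[(2S,3aR,7aS)-2-methyl-5-oxo-3a,4,5,7a-tetrahydro-2H-1,3-benzodioxol-7a-yl]hepta-2,4,6-trienoate
Product: 15 tert-butyl (2E,4E,6E)-7-[(2S,3aR,7aS)-6-iodo-2-methyl-5-oxo-3a,4,5,7a-tetrahydro-2H-1,3-benzodioxol-7a-yl]hepta-2,4,6-trienoate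
Conditions: I2 (2 equiv), pyridine/CH2Cl2 1:1, 0 → 25 °C, dark
Reagents that add atoms: iodine, II
Why: Johnson α-iodination (pyridine conjugate addition, iodination, elimination) touches only the remaining enone, and the base is too weak for retro-oxa-Michael, so both stereocentres are kept and the ring is now permanently unsymmetrical.

Step 7
Reactants: 16 (E)-hept-2-en-1-ol
Product: 17 (E)-1-bromohept-2-ene
Conditions: PBr3 (0.4 equiv), Et2O, 0 °C
Reagents that add atoms: phosphorus tribromide, BrP(Br)Br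
Why: SN2 bromination of a primary allylic alcohol with retention of the E alkene.

Step 8
Reactants: 17 (E)-1-bromohept-2-ene
Product: 18 (R)-3-methylhept-1-ene
Conditions: MeMgBr (1.2 equiv), CuBr·SMe2 (2 mol%), (R,Rp)-Taniaphos (2.4 mol%), CH2Cl2, −75 °C
Reagents that add atoms: methylmagnesium bromide, C[Mg]Br
Why: Cu-catalysed asymmetric allylic alkylation (SN2′) gives the branched alkene, and the ferrocenyl diphosphine ligand sets the (R) centre by face-selective γ-methylation.

Step 9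
Reactants: 18 (R)-3-methylhept-1-ene; 19 methacrolein
Product: 20 (R,E)-2,4-dimethyloct-2-enal
Conditions: 19 (5 equiv), second-generation Hoveyda–Grubbs catalyst RuCl2(H2IMes)(=CH-C6H4-2-OiPr) (5 mol%), CH2Cl2, 40 °C
Reagents that add atoms: none
Why: Olefin cross-metathesis with an excess of the 1,1-disubstituted enal gives the E trisubstituted enal under thermodynamic control without touching the allylic stereocentre.

Step 10
Reactants: 20 (R,E)-2,4-dimethyloct-2-enal; 21 2-chloroacetamide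
Product: 24 (2E,4E,6R)-4,6-dimethyldeca-2,4-dienamide, via phosphonium chloride 22 (not isolated), via carbamoylmethylene ylide 23 (not isolated)
Conditions: 21, PPh3, MeCN, 80 °C; then 20, K2CO3, 60 °C
Reagents that add atoms: none
Why: Wittig olefination with the stabilised ylide made in the flask is E-selective, and the mild base leaves the γ-stereocentre intact.

Step 11
Reactants: 15 tert-butyl (2E,4E,6E)-7-[(2S,3aR,7aS)-6-iodo-2-methyl-5-oxo-3a,4,5,7a-tetrahydro-2H-1,3-benzodioxol-7a-yl]hepta-2,4,6-trienoate; 24 (2E,4E,6R)-4,6-dimethyldeca-2,4-dienamide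
Product: 25 tert-butyl (2E,4E,6E)-7-[(2S,3aR,7aS)-6-{[(2E,4E,6R)-4,6-dimethyldeca-2,4-dienoyl]amino}-2-methyl-5-oxo-3a,4,5,7a-tetrahydro-2H-1,3-benzodioxol-7a-yl]hepta-2,4,6-trienoate
Conditions: CuI (15 mol%), N,N′-dimethylethylenediamine (30 mol%), Cs2CO3 (1.5 equiv), THF, 55 °C
Reagents that add atoms: none
Why: Goldberg-type Cu-catalysed amidation of the vinylic iodide forms the C2–N bond with the alkene in place; C4 can no longer be scrambled because the ring is unsymmetrical and any reversible oxa-Michael opening can only re-close cis.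

Step 12
Reactants: 25 tert-butyl (2E,4E,6E)-7-[(2S,3aR,7aS)-6-{[(2E,4E,6R)-4,6-dimethyldeca-2,4-dienoyl]amino}-2-methyl-5-oxo-3a,4,5,7a-tetrahydro-2H-1,3-benzodioxol-7a-yl]hepta-2,4,6-trienoate
Product: 26 (2E,4E,6E)-7-[(1S,6R)-3-{[(2E,4E,6R)-4,6-dimethyldeca-2,4-dienoyl]amino}-1,6-dihydroxy-4-oxocyclohex-2-en-1-yl]hepta-2,4,6-trienoic acid
Conditions: TFA/H2O/CH2Cl2 9:1:10, 0 → 25 °C
Reagents that add atoms: none
Why: One acidolysis step hydrolyses the ethylidene acetal and cleaves the tert-butyl ester (alkyl–oxygen fission), while the tertiary alcohol, flanked by two electron-poor π-systems, resists ionisation; no stereocentre is affected.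

Step 13
Reactants: 26 (2E,4E,6E)-7-[(1S,6R)-3-{[(2E,4E,6R)-4,6-dimethyldeca-2,4-dienoyl]amino}-1,6-dihydroxy-4-oxocyclohex-2-en-1-yl]hepta-2,4,6-trienoic acid; 27 2-amino-3-hydroxycyclopent-2-en-1-one
Product: 29 (2E,4E,6R)-N-[(3S,4R)-3,4-dihydroxy-3-{(1E,3E,5E)-7-[(2-hydroxy-5-oxocyclopent-1-en-1-yl)amino]-7-oxohepta-1,3,5-trien-1-yl}-6-oxocyclohex-1-en-1-yl]-4,6-dimethyldeca-2,4-dienamide, via O-acylisourea 28 (not isolated)
Conditions: 27 as its hydrochloride (1.5 equiv), EDC·HCl (1.3 equiv), N-methylmorpholine (3 equiv), DMF, 0 → 25 °C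
Reagents that add atoms: none
Why: Carbodiimide amide coupling, in which the amine outcompetes the hindered tertiary and secondary alcohols and any O-acylated enol transfers its acyl group to nitrogen.

**Compound list**

1 | furan | c1ccoc1 | starting material
2 | tert-butyl diazoacetate | CC(C)(C)OC(=O)C=[N+]=[N-] | starting material
3 | tert-butyl exo-2-oxabicyclo[3.1.0]hex-3-ene-6-carboxylate (racemic, one enantiomer drawn; not isolated) | CC(C)(C)OC(=O)[C@H]1[C@@H]2C=CO[C@H]12 | intermediate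
4 | tert-butyl (2E,4Z)-6-oxohexa-2,4-dienoate (not isolated) | CC(C)(C)OC(=O)/C=C/C=C\C=O | intermediate
5 | tert-butyl (2E,4E)-6-oxohexa-2,4-dienoate | CC(C)(C)OC(=O)/C=C/C=C/C=O | intermediate
6 | (methylsulfonyl)acetic acid | CS(=O)(=O)CC(=O)O | starting material
7 | 8-tert-butyl hydrogen (4E,6E)-2-(methylsulfonyl)octa-2,4,6-trienedioate (not isolated) | CS(=O)(=O)C(C(=O)O)=C/C=C/C=C/C(=O)OC(C)(C)C | intermediate
8 | tert-butyl (2E,4E,6E)-7-(methylsulfonyl)hepta-2,4,6-trienoate | CS(=O)(=O)/C=C/C=C/C=C/C(=O)OC(C)(C)C | intermediate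
9 | 4-hydroxycyclohexan-1-one | O=C1CCC(O)CC1 | starting material
10 | tert-butyl (2E,4E,6E)-7-(1-hydroxy-4-oxocyclohexyl)hepta-2,4,6-trienoate | O=C1CCC(O)(/C=C/C=C/C=C/C(=O)OC(C)(C)C)CC1 | intermediate
11 | tert-butyl (2E,4E,6E)-7-(1-hydroxy-4-oxocyclohex-2-en-1-yl)hepta-2,4,6-trienoate (racemic; not isolated) | O=C1C=CC(O)(/C=C/C=C/C=C/C(=O)OC(C)(C)C)CC1 | intermediate
12 | tert-butyl (2E,4E,6E)-7-(1-hydroxy-4-oxocyclohexa-2,5-dien-1-yl)hepta-2,4,6-trienoate | O=C1C=CC(O)(/C=C/C=C/C=C/C(=O)OC(C)(C)C)C=C1 | intermediate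
13 | tert-butyl (2E,4E,6E)-7-[1-(1-hydroxyethoxy)-4-oxocyclohexa-2,5-dien-1-yl]hepta-2,4,6-trienoate (not isolated) | CC(O)OC1(/C=C/C=C/C=C/C(=O)OC(C)(C)C)C=CC(=O)C=C1 | intermediate
14 | tert-butyl (2E,4E,6E)-7-[(2S,3aR,7aS)-2-methyl-5-oxo-3a,4,5,7a-tetrahydro-2H-1,3-benzodioxol-7a-yl]hepta-2,4,6-trienoate (cis-fused ethylidene acetal, methyl exo) | C1=C[C@@](O2)(/C=C/C=C/C=C/C(=O)OC(C)(C)C)[C@H](O[C@@H]2C)CC1=O | intermediate
15 | tert-butyl (2E,4E,6E)-7-[(2S,3aR,7aS)-6-iodo-2-methyl-5-oxo-3a,4,5,7a-tetrahydro-2H-1,3-benzodioxol-7a-yl]hepta-2,4,6-trienoate | IC1=C[C@@](O2)(/C=C/C=C/C=C/C(=O)OC(C)(C)C)[C@H](O[C@@H]2C)CC1=O | intermediate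
16 | (E)-hept-2-en-1-ol | CCCC/C=C/CO | starting material
17 | (E)-1-bromohept-2-ene | CCCC/C=C/CBr | intermediate
18 | (R)-3-methylhept-1-ene | CCCC[C@@H](C)C=C | intermediate
19 | methacrolein (2-methylprop-2-enal) | CC(=C)C=O | starting material
20 | (R,E)-2,4-dimethyloct-2-enal | CCCC[C@@H](C)/C=C(C)/C=O | intermediate
21 | 2-chloroacetamide | NC(=O)CCl | starting material
22 | (2-amino-2-oxoethyl)triphenylphosphonium chloride (not isolated) | NC(=O)C[P+](c1ccccc1)(c1ccccc1)c1ccccc1.[Cl-] | intermediate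
23 | 2-(triphenyl-λ5-phosphanylidene)acetamide (not isolated) | NC(=O)C=P(c1ccccc1)(c1ccccc1)c1ccccc1 | intermediate
24 | (2E,4E,6R)-4,6-dimethyldeca-2,4-dienamide | CCCC[C@@H](C)/C=C(C)/C=C/C(N)=O | intermediate
25 | tert-butyl (2E,4E,6E)-7-[(2S,3aR,7aS)-6-{[(2E,4E,6R)-4,6-dimethyldeca-2,4-dienoyl]amino}-2-methyl-5-oxo-3a,4,5,7a-tetrahydro-2H-1,3-benzodioxol-7a-yl]hepta-2,4,6-trienoate | CCCC[C@@H](C)/C=C(C)/C=C/C(=O)NC1=C[C@@](O2)(/C=C/C=C/C=C/C(=O)OC(C)(C)C)[C@H](O[C@@H]2C)CC1=O | intermediate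
26 | (2E,4E,6E)-7-[(1S,6R)-3-{[(2E,4E,6R)-4,6-dimethyldeca-2,4-dienoyl]amino}-1,6-dihydroxy-4-oxocyclohex-2-en-1-yl]hepta-2,4,6-trienoic acid | CCCC[C@@H](C)/C=C(C)/C=C/C(=O)NC1=C[C@@](O)(/C=C/C=C/C=C/C(=O)O)[C@H](O)CC1=O | intermediate
27 | 2-amino-3-hydroxycyclopent-2-en-1-one | NC1=C(O)CCC1=O | starting material
28 | O-acylisourea of 26 and EDC (not isolated) | CCCC[C@@H](C)/C=C(C)/C=C/C(=O)NC1=C[C@@](O)(/C=C/C=C/C=C/C(=O)OC(=NCC)NCCCN(C)C)[C@H](O)CC1=O | intermediate
29 | (2E,4E,6R)-N-[(3S,4R)-3,4-dihydroxy-3-{(1E,3E,5E)-7-[(2-hydroxy-5-oxocyclopent-1-en-1-yl)amino]-7-oxohepta-1,3,5-trien-1-yl}-6-oxocyclohex-1-en-1-yl]-4,6-dimethyldeca-2,4-dienamide | CCCC[C@@H](C)/C=C(C)/C=C/C(=O)NC1=C[C@@](O)(/C=C/C=C/C=C/C(=O)NC2=C(O)CCC2=O)[C@H](O)CC1=O | target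

**Summary**

Total step count: 13. Longest linear sequence: 9 steps (steps 1, 2, 3, 4, 5, 6, 11, 12, 13).

Steps most likely to fail:

Step 3 (radical C–H trienylation: unprecedented acceptor, possible attack at other triene positions or over-addition). The fallback replaces the radical union by a polar 1,2-addition and sets out from 5. Takai iodo-olefination of 5 (CrCl2, CHI3, THF, 0 °C) gives tert-butyl (2E,4E,6E)-7-iodohepta-2,4,6-trienoate F1. Iodine–magnesium exchange (iPrMgCl·LiCl, THF, −40 °C) gives [(1E,3E,5E)-7-tert-butoxy-7-oxohepta-1,3,5-trien-1-yl]magnesium chloride F2. F2 is added to an excess of commercial cyclohexane-1,4-dione (LaCl3·2LiCl, THF, −40 °C), and the mono-adduct is 10, where the route is rejoined.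

Step 5 (desymmetrisation: enantioselectivity with the trienyl substituent is untested). The fallback sets the diol by epoxidation and reductive opening and sets out from 12. Alkoxide-directed, tartrate-mediated asymmetric nucleophilic epoxidation (Ph3COOH, NaN(SiMe3)2, diisopropyl tartrate of the appropriate handedness, toluene, −40 °C) gives the syn-epoxy quinol tert-butyl (2E,4E,6E)-7-[(1R,2S,6S)-2-hydroxy-5-oxo-7-oxabicyclo[4.1.0]hept-3-en-2-yl]hepta-2,4,6-trienoate F3. Radical reductive opening of the epoxy ketone at the α-carbon with Cp2TiCl (from Cp2TiCl2 and Zn, THF, −20 °C) gives the cis-diol tert-butyl (2E,4E,6E)-7-[(1S,6R)-1,6-dihydroxy-4-oxocyclohex-2-en-1-yl]hepta-2,4,6-trienoate F4. Acetalisation of F4 (MeCH(OMe)2, PPTS, CH2Cl2) returns to the route at 14.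

Step 12 (global acidolysis: the β-hydroxy ketone, enamide and tertiary allylic alcohol may not survive aqueous TFA). The fallback reorders the end-game so that the free diol never meets strong acid and sets out from 25. Selective Lewis-acid cleavage of the tert-butyl ester (ZnBr2, CH2Cl2, 25 °C) gives (2E,4E,6E)-7-[(2S,3aR,7aS)-6-{[(2E,4E,6R)-4,6-dimethyldeca-2,4-dienoyl]amino}-2-methyl-5-oxo-3a,4,5,7a-tetrahydro-2H-1,3-benzodioxol-7a-yl]hepta-2,4,6-trienoic acid F5. Coupling of F5 with 27 (EDC·HCl, N-methylmorpholine, DMF) gives the acetal-protected target F6. Mild hydrolysis of the acetal in F6 (AcOH/H2O 4:1, 40 °C) then gives 29 directly.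

**Further compounds**

F1 | step 3 | tert-butyl (2E,4E,6E)-7-iodohepta-2,4,6-trienoate | CC(C)(C)OC(=O)/C=C/C=C/C=C/I
F2 | step 3 | [(1E,3E,5E)-7-tert-butoxy-7-oxohepta-1,3,5-trien-1-yl]magnesium chloride | CC(C)(C)OC(=O)/C=C/C=C/C=C/[Mg]Cl
F3 | step 5 | tert-butyl (2E,4E,6E)-7-[(1R,2S,6S)-2-hydroxy-5-oxo-7-oxabicyclo[4.1.0]hept-3-en-2-yl]hepta-2,4,6-trienoate | C1=C[C@@](O)(/C=C/C=C/C=C/C(=O)OC(C)(C)C)[C@H](O2)[C@H]2C1=O
F4 | step 5 | tert-butyl (2E,4E,6E)-7-[(1S,6R)-1,6-dihydroxy-4-oxocyclohex-2-en-1-yl]hepta-2,4,6-trienoate | C1=C[C@@](O)(/C=C/C=C/C=C/C(=O)OC(C)(C)C)[C@H](O)CC1=O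
F5 | step 12 | (2E,4E,6E)-7-[(2S,3aR,7aS)-6-{[(2E,4E,6R)-4,6-dimethyldeca-2,4-dienoyl]amino}-2-methyl-5-oxo-3a,4,5,7a-tetrahydro-2H-1,3-benzodioxol-7a-yl]hepta-2,4,6-trienoic acid | CCCC[C@@H](C)/C=C(C)/C=C/C(=O)NC1=C[C@@](O2)(/C=C/C=C/C=C/C(=O)O)[C@H](O[C@@H]2C)CC1=O
F6 | step 12 | (2E,4E,6R)-N-[(2S,3aR,7aS)-7a-{(1E,3E,5E)-7-[(2-hydroxy-5-oxocyclopent-1-en-1-yl)amino]-7-oxohepta-1,3,5-trien-1-yl}-2-methyl-5-oxo-3a,4,5,7a-tetrahydro-2H-1,3-benzodioxol-6-yl]-4,6-dimethyldeca-2,4-dienamide | CCCC[C@@H](C)/C=C(C)/C=C/C(=O)NC1=C[C@@](O2)(/C=C/C=C/C=C/C(=O)NC3=C(O)CCC3=O)[C@H](O[C@@H]2C)CC1=O
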